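Start from slowness: single product moves on to bis adduct far more slowly than it forms. The summer run at 1.00 h already holds 63.0% of single product against 9.0% of bis adduct.

| flask | starting material | coupling partner | remark | time |
|---|---|---|---|---|
| dawn | 0.25 M | 0.41 equiv | run made earlier |  |
| summer | 0.25 M | 0.90 equiv | run made earlier |  |
| delta | 0.25 M | 2.00 equiv |  | 8.0 h |
| beta | 0.25 M | 0.500 equiv |  | 8.0 h |

| run | time / h | bis adduct / % | single product / % | starting material / % |
|---|---|---|---|---|
| dawn | 1.33 | 0.6 | 30.5 | 59.8 |
| dawn | 3.00 | 2.8 | 31.8 | 59.3 |
| dawn | 4.00 | 0.2 | 30.6 | 60.5 |
| dawn | 6.00 | 1.2 | 31.6 | 60.3 |
| summer | 0.417 | 6.7 | 57.2 | 26.8 |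
| summer | 1.00 | 9.0 | 63.0 | 18.9 |
| summer | 2.50 | 9.5 | 61.5 | 19.9 |
| summer | 6.00 | 8.4 | 62.6 | 17.6 |

(scatter of a reading: 1 percentage point)



- which of these holds the largest part of the starting material at the end of delta (other mono adduct / starting material / single product / bis adduct)
- which of these holds the largest part of the starting material at the end of beta (other mono adduct / starting material / single product / bis adduct)
- amount of bis adduct at the end of delta, in percent of the starting material charged

Take the gap in the balance as other mono adduct. Then the dawn run at 6.00 h sends 20.4% of the consumed starting material down the route that does not end in single product, as a reading.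

Now solve delta at two extremes. In the first, single product is frozen, so bis adduct stops at that share. In the second, partner stays at its full surplus, the charge left once each starting molecule has taken one, 1.00 equiv. Single product then decays exponentially, the pseudo-first-order case.

Delta must lie between them: the surplus shrinks as bis adduct forms. Once starting material and other mono adduct have gone, partner left, counted in whatever form it stands, is surplus minus bis adduct, and single product is one minus bis adduct, so the two amounts are equal. The rate then goes as the square of that amount, and the reciprocal of single product climbs linearly with time, which leaves a long tail of single product above the exponential. I commit to that bracket and that shape. Beta, charged 0.500 equiv, has no surplus, so it should stop as dawn did. Each starting molecule that reacts takes at least one partner, so in beta at least 50.0% of starting material should stay, more than the 39.8% of single product that the dawn share allows at most.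

The forecast gives bis adduct for delta, starting material for beta and 77% of bis adduct, which it calls “sensitive to the small rate constant”.

Delta gives 71.6% of bis adduct, and 95.8% at 80.0 h.

    starting material + coupling partner → single product (k = 0.0143 M⁻¹ s⁻¹)
    starting material + coupling partner → other mono adduct (k = 0.00395 M⁻¹ s⁻¹)
    coupling partner + single product → bis adduct (k = 4.78 × 10⁻⁴ M⁻¹ s⁻¹)
    coupling partner + other mono adduct → bis adduct (k = 0.00950 M⁻¹ s⁻¹)
    coupling partner ⇌ dormant form (K = 0.540, k = 0.0476 s⁻¹)

Use the surplus on delta stopped at 5.0 h: take away its 62.7% of bis adduct and 0.0931 M of partner should remain. That flask holds 0.0605 M free and 0.0327 M as dormant form.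

(All runs are simulated for substances that don't exist; the scatter is artificial.)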